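Take the easy run first, dawn, where L is doubled. This is a reckoning of shares, with every amount a fraction of the E charged.

| flask | E | G | L | temperature | remark | time |
|---|---|---|---|---|---|---|
| dusk | 0.40 M | 0.50 equiv | 1.05 equiv | 45 °C | run made earlier |  |
| summer | 0.20 M | 0.50 equiv | 1.05 equiv | 60 °C | run made earlier |  |
| spring | 0.30 M | 0.50 equiv | 1.05 equiv | 45 °C | run made earlier |  |
| dawn | 0.40 M | 0.50 equiv | 2.1 equiv | 60 °C | run made earlier |  |
| oak | 0.40 M | 0.500 equiv | 1.05 equiv (fed, over 50 min) |  | the addition at 30 °C, then warmed to 60 °C; the feed brings no volume worth counting | 1.0 h |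
| maple | 0.40 M | 0.500 equiv | 1.05 equiv (fed, over 50 min) | 60 °C | all else is in the flask from the start; the feed brings no volume worth counting | 1.0 h |
| cedar | 0.40 M | 0.500 equiv | 1.05 equiv | 60 °C | everything together at the start | 1.0 h |
| ash | 0.40 M | 0.500 equiv (fed, over 50 min) | 1.05 equiv | 60 °C | all else is in the flask from the start; the feed brings no volume worth counting | 1.0 h |

- dusk (time / min: Z / %): 6.00: 0; 20.0: 7; 30.0: 6; 50.0: 9; 80.0: 14; 120: 16
- summer (time / min: Z / %): 5.00: 3; 10.0: 3; 15.0: 8; 20.0: 5; 25.0: 7; 30.0: 9; 40.0: 11
- spring (time / min: Z / %): 10.0: 1; 20.0: 4; 30.0: 7; 40.0: 9; 50.0: 10; 60.0: 7; 80.0: 12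
- dawn (time / min: Z / %): 3.00: 2; 10.0: 12; 15.0: 10; 25.0: 12; 40.0: 13

(standard deviation of a reading: 1.5 percentage points)



- the flask with the highest amount of Z, in percent of the E charged ("all alike" if they lie within 1.5 percentage points) (oak / maple / cedar / ash / all alike)
- final Z, as a percentage of the E charged, in oak
- final Z, as a percentage of the E charged, in maple
- final Z, as a percentage of the E charged, in cedar
- final Z, as a percentage of the E charged, in ash

1. Z in dawn levels off at about 12.5%, a reading from its last two points, while 0.50 equiv of G and 2.1 equiv of L were charged. We suppose the stop means E has been taken, and that the other 87.5% went with L.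

2. So we suppose that each E chooses between G and L, and we use this for the flasks at the 60 °C of dawn. We call the preference the selectivity factor: how readily E takes G compared with L, at equal fractions, so that G's share is factor × G / (factor × G + L). With charged amounts, dawn gives 0.600. Putting that answer back, with G and L midway between start and end, gives 0.543.

3. Cedar: by this factor, G's share at first is 20.5%. With midway amounts it becomes 24.8%.

4. Maple: L starts at zero, so in the first instants E meets G. In the middle L builds up, and at the end we take L as what the feed leaves over. Cedar's share put in gives 57.8%, which overshoots, being more than the 0.500 equiv of G charged. Going round from the midpoint of the two, 41.3%, gives 40.8%.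

5. Ash: G starts at zero, and a first round gives 9.20%. For G's share we commit to maple above cedar above ash, we take Z to follow that order, and we leave oak unreckoned.

The forecast said cedar, with oak 10%, maple 18%, cedar 20% and ash 15%, on the ground that “G seems to be spent in two ways”.

The flasks give maple as the highest: oak 11.4%, maple 21.5%, cedar 17.0%, ash 6.19%.

    E + G → J (k = 0.240 /M/min, Ea = 66.0 kJ/mol)
    L + J → Z (k = 0.440 /M/min, Ea = 71.0 kJ/mol)
    E + L → D (k = 0.320 /M/min, Ea = 84.0 kJ/mol)
    E + Z → Q (k = 0.390 /M/min, Ea = 79.0 kJ/mol)
    (constants at 60 °C)

Maple keeps 14% of its G at 1.0 h, so it spent G equal to 43.0% of the E charged, against our 40.8%. Our share counts G taken up, not Z: maple ends with 21.5% of Z beside 5.87% of J and 31.6% of Q, which holds two E. Now ash, with the factor 0.543 once more: the midpoint of 24.8% and 9.20% is 17.0%, and going round gives 12.4%. Ash keeps 73% of its G at 1.0 h, so it spent G equal to 13.3% of the E charged.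

The data stem from a simulated flask from invented constants, noise included.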